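**Retrosynthetic overview**
Ring A is numbered C1 (CH2OH), C2 (H), C3 (Br), C4 (OH), C5 (OH), C6 (CH2Ar). Ring B, the 3-bromo-4-hydroxyphenyl group, is bought intact as its methyl ether.
The plan rests on one feature of ring A: the C1 carbon substituent is meta to the C5 hydroxyl and the second oxygen sits on the adjacent C4. This is the pattern of a 3-hydroxybenzoate grown from a 3-ethoxycarbonyl-3,5-dienoic acid whose diene ends in an enol ether.
The key disconnection is C4-C5. Ring A, the only ring formed, closes from an acyclic acid through a dienylketene and a 6-pi electrocyclisation, and all six substituents are already on the chain.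
The acid is cut at C1=C2 (Horner-Wadsworth-Emmons reaction of a phosphonosuccinate with the isopropyl enol ether of bromomalonaldehyde) and at C6-CH2Ar (enolate benzylation).
The end game is deacetylation, ether cleavage and ester reduction, with the reduction last because the product is a para-hydroxybenzyl alcohol.

Key step: step 8

Remark: chain atoms carry the ring A numbers they will have after closure. C5 is the carboxyl carbon, C6 its alpha carbon, C1 the ester-bearing alkene carbon, C2 is CH, C3 is CBr and C4 is CH-O-i-Pr.
Assumption: enol ether 2 is taken as the Z isomer (O-i-Pr trans to CHO), the more stable form of this push-pull alkene.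

Step 1
Reactants: 1 2-bromomalonaldehyde
Product: 2 (Z)-2-bromo-3-isopropoxyprop-2-enal
Conditions: i-PrOH, p-TsOH·H2O (cat.), cyclohexane, reflux, azeotropic removal of water
Reagents that add atoms: propan-2-ol CC(C)O
Why: Acid-catalysed enol etherification of the fully enolised 1,3-dialdehyde (a vinylogous Fischer esterification) is driven by removal of water and should settle on the more stable isomer with O-i-Pr trans to CHO.

Step 2
Reactants: 3 triethyl phosphonoacetate; 4 tert-butyl bromoacetate
Product: 5 4-tert-butyl 1-ethyl 2-(diethoxyphosphoryl)butanedioate (racemic)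
Conditions: NaH, THF, 0 °C → rt
Reagents that add atoms: none
Why: SN2 alkylation of deprotonated 3 by a primary alpha-bromo ester is a standard malonate-type C-alkylation, and the new P-bearing stereocentre is racemic and vanishes in step 3.

Step 3
Reactants: 5 phosphonosuccinate; 2 (Z)-2-bromo-3-isopropoxyprop-2-enal
Product: 6 4-tert-butyl 1-ethyl (2E)-2-[(2Z)-2-bromo-3-isopropoxyprop-2-en-1-ylidene]butanedioate
Conditions: NaH (slight deficit), THF, 0 °C; then 2, 0 °C → rt
Reagents that add atoms: none
Why: In this Horner-Wadsworth-Emmons olefination of a non-enolisable aldehyde, alpha-substituted phosphonoacetates place the aldehyde residue trans to CO2Et, so C3 should end up cis to the CH2CO2t-Bu arm (E at C1=C2) while the C3=C4 geometry of 2 is carried through.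

Step 4
Reactants: 7 3-bromo-4-methoxybenzaldehyde
Product: 8 (3-bromo-4-methoxyphenyl)methanol
Conditions: NaBH4, MeOH, 0 °C
Reagents that add atoms: none
Why: Borohydride reduction of an aromatic aldehyde leaves the aryl bromide and the methyl ether untouched.

Step 5
Reactants: 8 (3-bromo-4-methoxyphenyl)methanol
Product: 9 3-bromo-4-methoxybenzyl bromide
Conditions: PBr3, CH2Cl2, 0 °C
Reagents that add atoms: phosphorus tribromide BrP(Br)Br
Why: Activation of the benzylic alcohol as a phosphite ester and SN2 displacement by bromide (PBr3 bromination) is reliable at an anisyl-type benzylic position.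

Step 6
Reactants: 6 diene diester; 9 3-bromo-4-methoxybenzyl bromide
Product: 10 1-tert-butyl 4-ethyl (3E)-2-(3-bromo-4-methoxybenzyl)-3-[(2Z)-2-bromo-3-isopropoxyprop-2-en-1-ylidene]butanedioate (racemic)
Conditions: LiN(SiMe3)2, THF, −78 °C; then 9, −78 → −40 °C; AcOH quench
Reagents that add atoms: none
Why: This is an enolate alkylation in which the CH2 between the tert-butyl ester and C1=C2 is by far the most acidic site, alkylidenesuccinates deprotonated there react with benzylic halides at the alpha carbon with the double bond left in place, the silylamide base and low temperature should spare the bromo enol ether, and the new C6 stereocentre is racemic and is erased in step 8.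

Step 7
Reactants: 10 benzylated diester
Product: 11 (3E,5Z)-5-bromo-2-(3-bromo-4-methoxybenzyl)-3-(ethoxycarbonyl)-6-isopropoxyhexa-3,5-dienoic acid (racemic)
Conditions: CF3CO2H, CH2Cl2 (anhydrous), 0 °C → rt; co-evaporation with toluene, no aqueous work-up
Reagents that add atoms: none
Why: Acidolysis of the tert-butyl ester (loss of the tert-butyl cation as isobutene) leaves the ethyl ester alone, and the enol ether, conjugated through the diene with CO2Et and deactivated by bromine, behaves like a vinylogous ester that cannot hydrolyse while water is excluded.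

Step 8
Reactants: 11 dienoic acid
Product: 15 ethyl 3-acetoxy-5-bromo-2-(3-bromo-4-methoxybenzyl)-4-isopropoxybenzoate, via mixed anhydride 12 (not isolated), via dienylketene 13 (not isolated), via cyclohexadienone 14 (not isolated)
Conditions: NaOAc, Ac2O, 120 °C
Reagents that add atoms: acetic anhydride CC(=O)OC(C)=O
Why: Ac2O turns acid 11 into mixed anhydride 12, acetate removes the C6-H that is activated by both the anhydride carbonyl and the C1=C2 bond, and loss of acetic acid gives dienylketene 13. A thermal disrotatory 6-pi electrocyclisation then joins the ketene carbon C5 to the enol ether carbon C4 and closes the six-membered ring A as dienone 14, which loses its C4 proton to become aromatic and is acetylated at the C5 oxygen by Ac2O to give 15. The closest known reactions are the Ac2O/NaOAc benzannulation of 3-alkoxycarbonyl-3,5-dienoic acids, the cyclisation of Stobbe half-esters of 3-furyl and 3-indolyl aldehydes, which also close onto the heteroatom-bearing carbon, and the thermal reclosure of dienylketenes formed by photolysis of 6-acyloxycyclohexa-2,4-dienones, whose terminus likewise carries oxygen. No stereocentre is created, and the racemic C6 centre of 11 is lost at the ketene stage. The closure needs C3 and C6 cis across C1=C2, which the E geometry from step 3 supplies, and a terminus that turns only hydrogen inward, which the Z enol ether supplies; C4 is then the only atom that can reach C5, so a single regioisomer is possible. Because C4 is not the nucleophilic carbon of the enol ether, a polar Friedel-Crafts-type acylation cannot replace the pericyclic path, which is why basic, ketene-forming conditions are used, and ring B stays out of the reaction since the CH2 group insulates it from the ketene.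

Step 9
Reactants: 15 aryl acetate
Product: 16 ethyl 5-bromo-2-(3-bromo-4-methoxybenzyl)-3-hydroxy-4-isopropoxybenzoate
Conditions: K2CO3 (cat.), EtOH, rt
Reagents that add atoms: none
Why: Base-catalysed transesterification cleaves the aryl acetate far faster than the hindered benzoate, and ethanol is the solvent so that any exchange at the C1 ester is degenerate.

Step 10
Reactants: 16 phenol
Product: 17 ethyl 5-bromo-2-(3-bromo-4-hydroxybenzyl)-3,4-dihydroxybenzoate
Conditions: BBr3 (5 equiv), CH2Cl2, −78 → 0 °C; then H2O
Reagents that add atoms: none
Why: Lewis-acid ether cleavage with BBr3 removes the secondary isopropyl group quickly and the ring B methyl ether on warming while an ethyl benzoate normally survives, and the deprotection comes before the reduction so that no benzylic alcohol meets BBr3.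

Step 11
Reactants: 17 triphenol ester
Product: 18 6-bromo-3-(3-bromo-4-hydroxybenzyl)-4-(hydroxymethyl)benzene-1,2-diol (target, achiral)
Conditions: i-Bu2AlH (8 equiv), THF, −78 → 0 °C; aq. potassium sodium tartrate, alcohol-free work-up
Reagents that add atoms: none
Why: i-Bu2AlH reduces the ester after the three phenols have been taken up as aluminium phenoxides (hence the excess), aryl bromides are inert, and low temperature with a near-neutral work-up should keep the para-hydroxybenzyl alcohol from ionising to a quinone methide.

**Compound list**
1 | 2-bromomalonaldehyde (2-bromopropanedial) | O=CC(Br)C=O | starting material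
2 | (Z)-2-bromo-3-isopropoxyprop-2-enal | O=C/C(Br)=C/OC(C)C | intermediate
3 | triethyl phosphonoacetate | CCOC(=O)CP(=O)(OCC)OCC | starting material
4 | tert-butyl bromoacetate | CC(C)(C)OC(=O)CBr | starting material
5 | 4-tert-butyl 1-ethyl 2-(diethoxyphosphoryl)butanedioate (racemic) | CCOC(=O)C(CC(=O)OC(C)(C)C)P(=O)(OCC)OCC | intermediate
6 | 4-tert-butyl 1-ethyl (2E)-2-[(2Z)-2-bromo-3-isopropoxyprop-2-en-1-ylidene]butanedioate | CCOC(=O)/C(CC(=O)OC(C)(C)C)=C/C(Br)=C/OC(C)C | intermediate
7 | 3-bromo-4-methoxybenzaldehyde | COc1ccc(C=O)cc1Br | starting material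
8 | (3-bromo-4-methoxyphenyl)methanol | COc1ccc(CO)cc1Br | intermediate
9 | 3-bromo-4-methoxybenzyl bromide | COc1ccc(CBr)cc1Br | intermediate
10 | 1-tert-butyl 4-ethyl (3E)-2-(3-bromo-4-methoxybenzyl)-3-[(2Z)-2-bromo-3-isopropoxyprop-2-en-1-ylidene]butanedioate (racemic) | CCOC(=O)/C(C(Cc1ccc(OC)c(Br)c1)C(=O)OC(C)(C)C)=C/C(Br)=C/OC(C)C | intermediate
11 | (3E,5Z)-5-bromo-2-(3-bromo-4-methoxybenzyl)-3-(ethoxycarbonyl)-6-isopropoxyhexa-3,5-dienoic acid (racemic) | CCOC(=O)/C(C(Cc1ccc(OC)c(Br)c1)C(=O)O)=C/C(Br)=C/OC(C)C | intermediate
12 | mixed anhydride of 11 with acetic acid | CCOC(=O)/C(C(Cc1ccc(OC)c(Br)c1)C(=O)OC(C)=O)=C/C(Br)=C/OC(C)C | intermediate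
13 | dienylketene, ethyl (2E,4Z)-4-bromo-2-[1-(3-bromo-4-methoxyphenyl)-3-oxoprop-2-en-2-yl]-5-isopropoxypenta-2,4-dienoate | CCOC(=O)/C(C(Cc1ccc(OC)c(Br)c1)=C=O)=C/C(Br)=C/OC(C)C | intermediate
14 | ethyl 5-bromo-2-(3-bromo-4-methoxybenzyl)-4-isopropoxy-3-oxocyclohexa-1,5-diene-1-carboxylate (racemic) | O=C1C(OC(C)C)C(Br)=CC(C(=O)OCC)=C1Cc1ccc(OC)c(Br)c1 | intermediate
15 | ethyl 3-acetoxy-5-bromo-2-(3-bromo-4-methoxybenzyl)-4-isopropoxybenzoate | CCOC(=O)c1cc(Br)c(OC(C)C)c(OC(C)=O)c1Cc1ccc(OC)c(Br)c1 | intermediate
16 | ethyl 5-bromo-2-(3-bromo-4-methoxybenzyl)-3-hydroxy-4-isopropoxybenzoate | CCOC(=O)c1cc(Br)c(OC(C)C)c(O)c1Cc1ccc(OC)c(Br)c1 | intermediate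
17 | ethyl 5-bromo-2-(3-bromo-4-hydroxybenzyl)-3,4-dihydroxybenzoate | CCOC(=O)c1cc(Br)c(O)c(O)c1Cc1ccc(O)c(Br)c1 | intermediate
18 | 6-bromo-3-(3-bromo-4-hydroxybenzyl)-4-(hydroxymethyl)benzene-1,2-diol | OCc1cc(Br)c(O)c(O)c1Cc1ccc(O)c(Br)c1 | target

**Step count**
Total: 11 steps. Longest linear sequence: 8 steps (1, 3, 6, 7, 8, 9, 10, 11). The branch 4, 5, 6, 7, 8, 9, 10, 11 is equally long.

**Steps most likely to fail**

1. Step 8.
- What may go wrong: acetic acid may leave the alpha-branched mixed anhydride slowly. Acetolysis or thermal breakdown of the bromo enol ether, or E/Z scrambling at C1=C2, could then overtake ring closure at 120 °C. The benzannulation also has no direct example with an alkoxy group on the closing terminus and bromine next to it.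
- Fallback: leave the anhydride manifold and make the same ketene by dehydrochlorination near room temperature, free of acetate and Ac2O.
- Setting out from 11, 1-chloro-N,N,2-trimethylprop-1-en-1-amine in CH2Cl2 at 0 °C (neutral, no HCl) should give (3E,5Z)-5-bromo-2-(3-bromo-4-methoxybenzyl)-3-(ethoxycarbonyl)-6-isopropoxyhexa-3,5-dienoyl chloride F1.
- Slow addition of F1 to Et3N in dilute toluene at 0 → 40 °C should generate 13, which closes through 14 and tautomerises to the free phenol.
- The route is rejoined at 16 and step 9 falls away.

2. Step 6.
- What may go wrong: the extended enolate may be alkylated at a remote carbon. Rotation about C1-C2 in the delocalised anion may cost the E geometry. The anion may also expel bromide (vinylogous dehydrobromination).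
- Fallback: put the benzyl group in before the diene exists.
- Setting out from 9, alkylation of diethyl succinate (LiN(i-Pr)2, THF, −78 °C) should give diethyl 2-(3-bromo-4-methoxybenzyl)succinate F2.
- Stobbe condensation of F2 with aldehyde 2 (KOt-Bu, t-BuOH/THF, 0 °C → rt) takes place at the unsubstituted CH2.
- Lactonisation onto the ester next to the benzyl-bearing carbon, followed by E1cB opening, frees exactly that carboxyl group. The carboxylate charge shields the product from further deprotonation.
- The route is rejoined at 11, and steps 2, 3, 6 and 7 are bypassed.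

3. Step 3.
- What may go wrong: the soft phosphonate carbanion may attack the alkoxy-bearing carbon of 2 with loss of isopropoxide in place of carbonyl addition, or E selectivity may erode.
- Fallback: replace the phosphonate olefination by an aldol-based one.
- Setting out from 2, Stobbe condensation with diethyl succinate (KOt-Bu, t-BuOH/THF, 0 °C) uses a harder ester enolate whose carbonyl adduct is trapped by lactonisation. It should give (3E,5Z)-5-bromo-3-(ethoxycarbonyl)-6-isopropoxyhexa-3,5-dienoic acid F3.
- Esterification of F3 with tert-butyl 2,2,2-trichloroacetimidate (CH2Cl2/cyclohexane, rt) comes back to the route at 6.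

**Further compounds**
F1 | step 8 | (3E,5Z)-5-bromo-2-(3-bromo-4-methoxybenzyl)-3-(ethoxycarbonyl)-6-isopropoxyhexa-3,5-dienoyl chloride | CCOC(=O)/C(C(Cc1ccc(OC)c(Br)c1)C(=O)Cl)=C/C(Br)=C/OC(C)C
F2 | step 6 | diethyl 2-(3-bromo-4-methoxybenzyl)succinate | CCOC(=O)CC(Cc1ccc(OC)c(Br)c1)C(=O)OCC
F3 | step 3 | (3E,5Z)-5-bromo-3-(ethoxycarbonyl)-6-isopropoxyhexa-3,5-dienoic acid | CCOC(=O)/C(CC(=O)O)=C/C(Br)=C/OC(C)C
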